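The reading comes at 2.5 d, well after the 10 h feed has ended, so I ask how much X the catalyst can turn out by then.

| flask | G | Q | remark | time |
|---|---|---|---|---|
| alder | 0.11 M (fed, over 10 h) | 0.75 mol% | run made earlier |  |
| flask | 0.11 M (fed, over 10 h) | 0.5 mol% |  | 2.5 d |

alder run (percent of the G charged)

| time / h | X / % | G / % |
|---|---|---|
| 1.50 | 1.2 | 13.3 |
| 3.00 | 3.1 | 26.3 |
| 5.00 | 5.1 | 44.0 |
| 6.00 | 6.2 | 52.3 |

(readings scatter by 0.3 percentage points)

- the numbers in the tables scatter with a standard deviation of 0.3 percentage points
- steps under discussion: D -> L; L <-> Q + X; G + Q <-> D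
- percentages count the whole charge, also what has not yet gone in
- no earlier run changes the charge of Q; that part of a forecast is a guess

* the X in the flask at 2.5 d, as a percentage of the G charged
* the G in the flask at 2.5 d, as a percentage of the G charged

X climbs steadily in the alder run, so I read a turnover frequency w, the X made per hour per unit of Q charged, from its first and last readings:

w = (rise in X) / (elapsed time × loading) = 1.48 h⁻¹

For this flask, with loading n and reading time t:

Θ = w n t = 0.444

Θ is the capacity ratio, the share of the G charged that the catalyst can turn over by the reading at the alder pace. In this picture the crossing lies at Θ = 1: below it the catalyst sets the pace, and above it G is the limiting reagent. This flask lies below, so I commit to X near 44.4% and G near 55.6%.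

Is one number enough? In the alder run, as G climbs from 13.3% to 52.3%, w reads 1.69 h⁻¹ and then 1.38 h⁻¹, which I take as one value given the scatter. But in that run X over G reads 0.118 at 3.00 h and 0.119 at 6.00 h, so X does not gain on G in these readings, and the scaling with Q is a guess.

The forecast gives X 37% and G 62.5%, lower in X than my figure, with the warning “so the rate may sag”.

At 2.5 d the flask holds X 51.6% and G 47.9%, which is 15 percentage points more X than the forecast and 7.2 points more than Θ.

D → L (k = 1.60 min⁻¹); L ⇌ Q + X (K = 0.210 M, k = 0.0310 min⁻¹); G + Q ⇌ D (K = 8.20 L mol⁻¹, k = 49.0 L mol⁻¹ min⁻¹) In this flask at 2.50 d, L is 93.0% of the catalyst charged, against 95.3% at the end of the feed. A neighbour flask with 2 mol% of Q has Θ = 1.78, above the crossing, and there G stands at 0% and X at 99.3%.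

The data were computed with made-up constants; the scatter is artificial.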